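**Retrosynthetic overview**
1. Target ⇒ C8,C12-diol; both acetates go on together in the last step.
2. Diol ⇒ α-methylene-β-hydroxy-γ-lactone + C8 homoallylic alcohol; cross-metathesis makes the exocyclic C10=C11 alkene.
3. Lactone (the only ring, closed once, before the fragments are joined) ⇒ key C–O bond O–C13 by oxidative allylic lactonisation of a 3-hydroxy-2-methylene-4-enoic acid ⇒ asymmetric Morita–Baylis–Hillman adduct of (E)-4-methylpent-2-enal.
4. Homoallylic alcohol ⇒ asymmetric allylboration of 8-oxoneryl benzoate ⇒ allylic oxidation of neryl benzoate ⇒ nerol.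

Assumption: skeleton positions are numbered as for an acyclic diterpene (C1 = CH2OBz, C8 = side-chain carbinol, C12 and C13 = lactone C4 and C5); the target read from the SMILES is 2Z,6E,10E,8R,12S,13R (lactone 4S,5R, substituents trans).
Assumption: in step 6 the diselenide antipode used is the one matched to the hydroxy acid; both antipodes are equally accessible.

**Route**

Step 1
Reactants: 1 nerol, (2Z)-3,7-dimethylocta-2,6-dien-1-ol
Product: 2 neryl benzoate, (2Z)-3,7-dimethylocta-2,6-dien-1-yl benzoate
Conditions: BzCl (1.2 equiv), Et3N (1.5 equiv), DMAP (5 mol%), CH2Cl2, 0 → 23 °C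
Reagents that add atoms: benzoyl chloride, O=C(Cl)c1ccccc1
Why: DMAP-catalysed O-acylation (nucleophilic acyl substitution) of the primary allylic alcohol, which forms no stereocentre and leaves the 2Z alkene untouched.

Step 2
Reactants: 2 neryl benzoate
Product: 4 (2Z,6E)-3,7-dimethyl-8-oxoocta-2,6-dien-1-yl benzoate, via 8-hydroxyneryl benzoate 3 (not isolated)
Conditions: SeO2 (0.3 equiv), tBuOOH (3 equiv), salicylic acid (10 mol%), CH2Cl2, 23 °C; aqueous Na2S2O3 wash; then MnO2 (15 equiv), CH2Cl2, 23 °C
Reagents that add atoms: tert-butyl hydroperoxide (terminal oxygen source), CC(C)(C)OO; selenium dioxide (catalytic oxygen carrier), O=[Se]=O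
Why: Riley allylic oxidation (ene reaction, then [2,3]-sigmatropic shift) attacks the E-methyl group of the electron-richer 6,7-alkene (the 2,3-alkene is deactivated by the allylic benzoate), and MnO2 then converges the alcohol/aldehyde mixture onto the 6E enal without touching ester or alkenes.

Step 3
Reactants: 4 (2Z,6E)-3,7-dimethyl-8-oxoocta-2,6-dien-1-yl benzoate
Product: 6 (2Z,6E,8R)-8-hydroxy-3,7-dimethylundeca-2,6,10-trien-1-yl benzoate, via pinacol borate ester 5 (not isolated)
Conditions: allylB(pin) (1.3 equiv), (R)-TRIP [(R)-3,3′-bis(2,4,6-triisopropylphenyl)-1,1′-binaphthyl-2,2′-diyl hydrogen phosphate, 5 mol%], 4 Å MS, toluene, −30 °C; aqueous NaHCO3 work-up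
Reagents that add atoms: allylboronic acid pinacol ester, C=CCB1OC(C)(C)C(C)(C)O1
Why: Chiral phosphoric acid-catalysed allylboration through a closed chair transition state, in which the (R)-acid directs the allyl group to the Re face of the enal carbonyl (the sense recalled for aryl and alkenyl aldehydes; the (S)-acid is used if it proves opposite), setting C8 as R; the B–O bond of 5 is hydrolysed on work-up.

Step 4
Reactants: 7 (2E)-4-methylpent-2-enal; 8 1,1,1,3,3,3-hexafluoropropan-2-yl prop-2-enoate (1.3 equiv)
Product: 9 1,1,1,3,3,3-hexafluoropropan-2-yl (3R,4E)-3-hydroxy-6-methyl-2-methylidenehept-4-enoate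
Conditions: β-isocupreidine (β-ICD, 10 mol%), DMF, −55 °C, 48–72 h
Reagents that add atoms: none
Why: Asymmetric Morita–Baylis–Hillman reaction in which the quinuclidine nitrogen of β-ICD adds to the activated acrylate and its phenolic OH steers the aldol and proton-transfer steps, giving the 3R carbinol (the future lactone C4, target C12) as it does for aryl, alkyl and alkenyl aldehydes.

Step 5
Reactants: 9 hexafluoroisopropyl (3R,4E)-3-hydroxy-6-methyl-2-methylidenehept-4-enoate
Product: 10 (3R,4E)-3-hydroxy-6-methyl-2-methylidenehept-4-enoic acid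
Conditions: LiOH·H2O (2.5 equiv), THF/H2O 3:1, 0 °C, 1 h; then 1 M HCl to pH 3
Reagents that add atoms: lithium hydroxide, [Li+].[OH-]
Why: Saponification (acyl substitution) of the activated hexafluoroisopropyl ester is fast at 0 °C, so retro-aldol and conjugate addition are outrun and the carbinol centre is untouched.

Step 6
Reactants: 10 (3R,4E)-3-hydroxy-6-methyl-2-methylidenehept-4-enoic acid
Product: 11 (4S,5R)-4-hydroxy-3-methylidene-5-(2-methylprop-1-en-1-yl)oxolan-2-one
Conditions: C2-symmetric bis[2-(1-methoxyethyl)phenyl] diselenide (10 mol%) in the antipode that leads to the 5R lactone, NFSI (1.1 equiv), 4 Å MS, toluene, 0 → 23 °C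
Reagents that add atoms: none
Why: Proposed new method: a chiral selenium π-acid-catalysed, catalyst-controlled trans-selective 5-exo oxidative allylic lactonisation, in which NFSI turns the diselenide into an arylselenenyl electrophile that adds reversibly to the electron-richer E-disubstituted alkene (the acrylate alkene is inert), the carboxylate opens the seleniranium ion anti at the carbon next to the carbinol (C–O bond and ring closure), and NFSI then oxidises the catalyst-bound alkyl aryl selenide to a tetravalent selenium species that syn-eliminates towards the tertiary isopropyl C–H (away from the oxygen-bearing carbon) to unveil the isobutenyl group and return the catalyst; the new stereocentre (lactone C5, R, trans to the C4 hydroxyl) is set in the anti-selenolactonisation by the matched catalyst antipode, helped by the reversibility of that step, which drains material through the more stable trans adduct before the irreversible elimination; the closest known chemistry is achiral diselenide/NFSI oxidative allylic esterification and lactonisation, stoichiometric selenolactonisation–selenoxide elimination, and chiral-selenium-catalysed 5-endo oxidative lactonisation of β,γ-unsaturated acids to butenolides, none of which has been shown for a diastereocontrolled 5-exo closure with alkene transposition on a 3-hydroxy-2-methylene-4-enoic acid.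

Step 7
Reactants: 6 (2Z,6E,8R)-8-hydroxy-3,7-dimethylundeca-2,6,10-trien-1-yl benzoate (2 equiv); 11 (4S,5R)-4-hydroxy-3-methylidene-5-(2-methylprop-1-en-1-yl)oxolan-2-one
Product: 12 (2Z,6E,8R)-8-hydroxy-10-[(3E,4S,5R)-4-hydroxy-5-(2-methylprop-1-en-1-yl)-2-oxooxolan-3-ylidene]-3,7-dimethyldeca-2,6-dien-1-yl benzoate
Conditions: second-generation Hoveyda–Grubbs catalyst RuCl2(H2IMes)(=CH-C6H4-2-OiPr) (10 mol%), 2,6-dichloro-1,4-benzoquinone (10 mol%), CH2Cl2, 40 °C
Reagents that add atoms: none
Why: Olefin cross-metathesis of the terminal alkene of 6 with the α-methylene lactone (the quinone suppresses Ru–H isomerisation to the endocyclic isomer), the hindered trisubstituted alkenes being expected to stay out and the E-alkylidene (chain anti to the lactone carbonyl) being the expected thermodynamic product reached by secondary metathesis.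

Step 8
Reactants: 12 the C8,C12-diol
Product: 13 (2Z,6E,8R)-8-acetoxy-10-[(3E,4S,5R)-4-acetoxy-5-(2-methylprop-1-en-1-yl)-2-oxooxolan-3-ylidene]-3,7-dimethyldeca-2,6-dien-1-yl benzoate (CNP0262857.1)
Conditions: Ac2O (4 equiv), pyridine, CH2Cl2, 0 → 23 °C
Reagents that add atoms: acetic anhydride, CC(=O)OC(C)=O
Why: Acylation of both secondary alcohols with retention (pyridine without DMAP, to avoid SN2′ attack on the newly formed allylic acetate next to the enoate), so no stereocentre or alkene is touched.

**Compound list**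
1 | nerol, (2Z)-3,7-dimethylocta-2,6-dien-1-ol | CC(C)=CCC/C(C)=C\CO | starting material
2 | neryl benzoate, (2Z)-3,7-dimethylocta-2,6-dien-1-yl benzoate | CC(C)=CCC/C(C)=C\COC(=O)c1ccccc1 | intermediate
3 | 8-hydroxyneryl benzoate, (2Z,6E)-8-hydroxy-3,7-dimethylocta-2,6-dien-1-yl benzoate | OC/C(C)=C/CC/C(C)=C\COC(=O)c1ccccc1 | intermediate (not isolated)
4 | (2Z,6E)-3,7-dimethyl-8-oxoocta-2,6-dien-1-yl benzoate | O=C/C(C)=C/CC/C(C)=C\COC(=O)c1ccccc1 | intermediate
5 | pinacol borate ester of 6, (2Z,6E,8R)-3,7-dimethyl-8-[(4,4,5,5-tetramethyl-1,3,2-dioxaborolan-2-yl)oxy]undeca-2,6,10-trien-1-yl benzoate | C=CC[C@@H](OB1OC(C)(C)C(C)(C)O1)/C(C)=C/CC/C(C)=C\COC(=O)c1ccccc1 | intermediate (not isolated)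
6 | (2Z,6E,8R)-8-hydroxy-3,7-dimethylundeca-2,6,10-trien-1-yl benzoate | C=CC[C@@H](O)/C(C)=C/CC/C(C)=C\COC(=O)c1ccccc1 | intermediate
7 | (2E)-4-methylpent-2-enal | O=C/C=C/C(C)C | starting material
8 | 1,1,1,3,3,3-hexafluoropropan-2-yl prop-2-enoate | C=CC(=O)OC(C(F)(F)F)C(F)(F)F | starting material
9 | 1,1,1,3,3,3-hexafluoropropan-2-yl (3R,4E)-3-hydroxy-6-methyl-2-methylidenehept-4-enoate | C=C(C(=O)OC(C(F)(F)F)C(F)(F)F)[C@H](O)/C=C/C(C)C | intermediate
10 | (3R,4E)-3-hydroxy-6-methyl-2-methylidenehept-4-enoic acid | C=C(C(=O)O)[C@H](O)/C=C/C(C)C | intermediate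
11 | (4S,5R)-4-hydroxy-3-methylidene-5-(2-methylprop-1-en-1-yl)oxolan-2-one | C=C1C(=O)O[C@H](C=C(C)C)[C@H]1O | intermediate
12 | (2Z,6E,8R)-8-hydroxy-10-[(3E,4S,5R)-4-hydroxy-5-(2-methylprop-1-en-1-yl)-2-oxooxolan-3-ylidene]-3,7-dimethyldeca-2,6-dien-1-yl benzoate | O[C@H](C/C=C1/C(=O)O[C@H](C=C(C)C)[C@H]1O)/C(C)=C/CC/C(C)=C\COC(=O)c1ccccc1 | intermediate
13 | (2Z,6E,8R)-8-acetoxy-10-[(3E,4S,5R)-4-acetoxy-5-(2-methylprop-1-en-1-yl)-2-oxooxolan-3-ylidene]-3,7-dimethyldeca-2,6-dien-1-yl benzoate | CC(=O)O[C@H](C/C=C1/C(=O)O[C@H](C=C(C)C)[C@H]1OC(C)=O)/C(C)=C/CC/C(C)=C\COC(=O)c1ccccc1 | target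

**Step count**
Total: 8 steps. Longest linear sequence: 5 steps (1 → 2 → 3 → 7 → 8, or 4 → 5 → 6 → 7 → 8).

**Three steps most likely to fail**

Step 6 (the proposed new lactonisation). Risks are the cis lactone (3-hydroxy-4-enoic acids tend to cyclise cis under kinetic control), 6-endo closure, a second selenium attack on the new trisubstituted alkene, and capture of the seleniranium ion by the sulfonimide.

Step 7 (cross-metathesis). Risks are low reactivity of the hindered 1,1-disubstituted alkene next to the carbinol, homodimerisation of 6, loss of isobutene from the isobutenyl group, and E/Z control. The fallback sets out from 6 and 11 and replaces the intermolecular coupling by a temporary silicon tether. iPr2SiCl2 and imidazole (CH2Cl2, 0 °C; 11 first, then 6) give the mixed diisopropylsilyl ketal joining O8 of 6 to O4 of 11, F1. Ring-closing metathesis (second-generation Grubbs catalyst RuCl2(PCy3)(H2IMes)(=CHPh), toluene, 80 °C) closes the eight-membered 2,2-diisopropyl-1,3-dioxa-2-silacyclooct-5-ene fused to the lactone, F2. Its ring forces C9 cis to C12, which is the required E-alkylidene. HF·pyridine (THF, 0 °C) removes the tether and returns the route at 12.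

Step 4 (asymmetric Morita–Baylis–Hillman reaction with an aliphatic enal). Risks are slow conversion, dioxanone by-product and eroded ee. The fallback sets out from 7 and replaces asymmetric catalysis by a resolution. Methyl acrylate and DABCO (neat, 23 °C) give racemic methyl (4E)-3-hydroxy-6-methyl-2-methylidenehept-4-enoate F3. Sharpless kinetic resolution (Ti(OiPr)4, D-(−)-diisopropyl tartrate, tBuOOH 0.6 equiv, 4 Å MS, CH2Cl2, −20 °C) epoxidises the E-allylic alkene of the S alcohol. The recovered alcohol is methyl (3R,4E)-3-hydroxy-6-methyl-2-methylidenehept-4-enoate F4. The consumed enantiomer ends as methyl (3R)-3-hydroxy-2-methylidene-3-[(2R,3R)-3-(propan-2-yl)oxiran-2-yl]propanoate F5 and is separated. LiOH (THF/H2O, 0 °C), then HCl, converts F4 into 10, where the route is rejoined (9 is bypassed).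

**Further compounds**
F1 | step 7 | mixed diisopropylsilyl ketal joining O8 of 6 to O4 of 11 | C=CC[C@@H](O[Si](C(C)C)(C(C)C)O[C@H]1C(=C)C(=O)O[C@@H]1C=C(C)C)/C(C)=C/CC/C(C)=C\COC(=O)c1ccccc1
F2 | step 7 | ring-closed eight-membered 2,2-diisopropyl-1,3-dioxa-2-silacyclooct-5-ene fused to the lactone (silylene derivative of 12) | CC(C)[Si]2(C(C)C)O[C@H](C/C=C1/C(=O)O[C@H](C=C(C)C)[C@H]1O2)/C(C)=C/CC/C(C)=C\COC(=O)c1ccccc1
F3 | step 4 | methyl (4E)-3-hydroxy-6-methyl-2-methylidenehept-4-enoate, racemic | C=C(C(=O)OC)C(O)/C=C/C(C)C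
F4 | step 4 | methyl (3R,4E)-3-hydroxy-6-methyl-2-methylidenehept-4-enoate | C=C(C(=O)OC)[C@H](O)/C=C/C(C)C
F5 | step 4 | methyl (3R)-3-hydroxy-2-methylidene-3-[(2R,3R)-3-(propan-2-yl)oxiran-2-yl]propanoate | C=C(C(=O)OC)[C@@H](O)[C@H]1O[C@@H]1C(C)C
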